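The five-membered ring is disconnected at C1–C7a and C2–C3. In ring A (the fused benzene ring) the ketone-bearing carbon C3a is flanked by the oxygenated C4 and by a single free ortho C–H, C7a, so a diaryl ketone at C3 can guide rhodium to C7a. An internal alkyne then supplies C1, C2 and C8, and the alkenyl–rhodium adds to the ketone. One enantioselective operation thus forms both bonds, the carbocycle and a C3 carbinol that later relays configuration to C1, C2 and C3. The precursor is the tetramethoxybenzophenone plus a 1,3-bis(4-methoxyphenyl)propyne with C8 as a methyl-protected carbinol, which fixes the insertion sense.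

Key step: step 3

Numbering and labels: target numbering is kept for every intermediate. C1 carries C8 (ring B sits on C8), C2 carries ring C (4-oxyphenyl), C3 carries ring D (3,5-dioxyphenyl). Ring A is C3a–C7a with oxygen on C4 and C6.

Remark on the alkyne: a conjugated alkynone would be expected to insert into the aryl–rhodium bond in the conjugate sense (new C–C bond at the aryl-bearing alkyne carbon, rhodium next to the carbonyl). That would put the aroyl group on C2, so C8 is carried through the annulation as a methyl-protected carbinol and oxidised directly afterwards.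

Ligand: CpX is the cyclopentadienyl ligand fused through two CH2 groups to the 2,2′-positions of a 1,1′-binaphthyl bearing 3,3′-OMe groups. The ligand is defined as the antipode that gives the (R)-carbinol; a first run shows which one that is.

Step 1
Reactants: 1 1,3-dimethoxybenzene; 2 3,5-dimethoxybenzoyl chloride
Product: 3 (2,4-dimethoxyphenyl)(3,5-dimethoxyphenyl)methanone
Conditions: AlCl3 (1.1 equiv), CH2Cl2, 0 °C
Reagents that add atoms: none
Why: Friedel–Crafts acylation, in which the acylium ion attacks C4 of the resorcinol dimethyl ether (para to one methoxy group, ortho to the other, the position between them being hindered), and one equivalent of AlCl3 at 0 °C avoids cleavage of the methoxy group ortho to the new ketone.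

Step 2
Reactants: 4 4-ethynylanisole; 5 4-methoxybenzaldehyde
Product: 8 racemic 1-methoxy-4-[3-methoxy-3-(4-methoxyphenyl)prop-1-yn-1-yl]benzene, via lithium acetylide 6 (not isolated), via lithium alkoxide 7 (not isolated)
Conditions: n-BuLi, THF, −78 °C; then 5; then MeI, DMPU, −78 °C to rt
Reagents that add atoms: iodomethane, CI
Why: Addition of a lithium acetylide to a non-enolisable aldehyde followed by Williamson O-methylation of the lithium alkoxide in the same flask (DMPU loosens the ion pair); the product is racemic, which is harmless because C8 becomes a carbonyl carbon in step 4.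

Step 3
Reactants: 3 (2,4-dimethoxyphenyl)(3,5-dimethoxyphenyl)methanone; 8 racemic 1-methoxy-4-[3-methoxy-3-(4-methoxyphenyl)prop-1-yn-1-yl]benzene (1.5 equiv)
Product: 9 (1R)-1-(3,5-dimethoxyphenyl)-5,7-dimethoxy-3-[methoxy(4-methoxyphenyl)methyl]-2-(4-methoxyphenyl)-1H-inden-1-ol (the carbinol carbon is C3 of the target; both C8 epimers)
Conditions: [Rh(CpX)(C2H4)2] (5 mol %), (PhCO2)2 (5 mol %), AgSbF6 (10 mol %), Cu(OAc)2 (1 equiv), ClCH2CH2Cl, 80 °C
Reagents that add atoms: none
Why: Proposed new method: dibenzoyl peroxide oxidises the monovalent rhodium precatalyst to a trivalent rhodium benzoate, which after ionisation by AgSbF6 cleaves the C7a–H bond with carboxylate assistance to give a five-membered rhodacycle anchored on the ketone oxygen; alkyne 8 inserts into the Rh–C7a bond, the alkenyl–rhodium adds to the C3 carbonyl and protonolysis of the rhodium alkoxide returns the catalyst without net redox change. The closest known reactions are the [RhCl2(C5Me5)]2/AgSbF6/Cu(OAc)2 annulation of aryl ketones with internal alkynes to racemic 1H-inden-1-ols and enantioselective C–H annulations under chiral cyclopentadienyl rhodium catalysts, the new element being their combination on a diaryl ketone. The carbocycle closes in two events, intermolecular syn carbometalation (C1–C7a) and then intramolecular 1,2-addition of C2 to the ketone (C2–C3, 5-exo-trig with respect to the new ring). The C3 stereocentre is set in that addition by the chiral cyclopentadienyl ligand, whose binaphthyl wall leaves one face of the bound ketone open to the alkenyl group, while the racemic C8 centre is a spectator, so 9 should form as two C8 epimers of one C3 configuration. Site selectivity rests on C7a–H being the only ortho C–H not flanked by an oxygen substituent (both ortho C–H bonds of ring D lie between the carbonyl-bearing carbon and a methoxy-bearing carbon) and on the ortho/para methoxy groups that keep the carbonyl conjugated with ring A. Insertion regiochemistry rests on the aryl/alkyl bias of the alkyne, the sp3-substituted carbon bonding to C7a and the aryl-bearing carbon to rhodium, and the product carries no ketone that could direct a second metalation.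

Step 4
Reactants: 9 (1R)-1-(3,5-dimethoxyphenyl)-5,7-dimethoxy-3-[methoxy(4-methoxyphenyl)methyl]-2-(4-methoxyphenyl)-1H-inden-1-ol
Product: 10 [(1R)-1-(3,5-dimethoxyphenyl)-1-hydroxy-5,7-dimethoxy-2-(4-methoxyphenyl)-1H-inden-3-yl](4-methoxyphenyl)methanone
Conditions: DDQ (1.5 equiv), CH2Cl2/pH 7 buffer (10:1), 0 °C to rt
Reagents that add atoms: water, O
Why: Oxidative cleavage of a para-methoxybenzyl-type ether with DDQ, in which hydride is abstracted from C8–H (at once allylic, para-methoxybenzylic and α to oxygen) and water converts the oxocarbenium ion into the ketone, so both C8 epimers converge on one enone while the tertiary carbinol, which has no such hydrogen, is left alone.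

Step 5
Reactants: 10 [(1R)-1-(3,5-dimethoxyphenyl)-1-hydroxy-5,7-dimethoxy-2-(4-methoxyphenyl)-1H-inden-3-yl](4-methoxyphenyl)methanone
Product: 11 [(1R,2R,3S)-3-(3,5-dimethoxyphenyl)-3-hydroxy-4,6-dimethoxy-2-(4-methoxyphenyl)-2,3-dihydro-1H-inden-1-yl](4-methoxyphenyl)methanone
Conditions: [Ir(cod)(PCy3)(py)]PF6 (10 mol %), H2 (10 bar), CH2Cl2, rt
Reagents that add atoms: none
Why: Hydroxyl-directed homogeneous hydrogenation, in which the allylic C3 hydroxyl binds the cationic monovalent iridium centre and both hydrogens are delivered syn to C1 and C2 from the hydroxyl face, which is also the face remote from ring D, so the aroyl group and ring C should end cis to each other and to ring D while the ketone and the aryl ethers are not reduced.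

Step 6
Reactants: 11 [(1R,2R,3S)-3-(3,5-dimethoxyphenyl)-3-hydroxy-4,6-dimethoxy-2-(4-methoxyphenyl)-2,3-dihydro-1H-inden-1-yl](4-methoxyphenyl)methanone
Product: 12 [(1R,2R,3R)-3-(3,5-dimethoxyphenyl)-4,6-dimethoxy-2-(4-methoxyphenyl)-2,3-dihydro-1H-inden-1-yl](4-methoxyphenyl)methanone
Conditions: Et3SiH (5 equiv), CF3CO2H (10 equiv), CH2Cl2, −40 to 0 °C
Reagents that add atoms: none
Why: Ionic hydrogenation, in which CF3CO2H ionises the tertiary doubly benzylic carbinol to a C3 cation stabilised by ring D and by the C4 and C6 oxygens and Et3SiH delivers hydride to the face anti to ring C on C2 and to the aroyl group on C1, placing ring D cis to both and completing the all-cis triad; low temperature and excess silane keep proton loss from C2 and enolisation at C1 behind hydride capture.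

Step 7
Reactants: 12 [(1R,2R,3R)-3-(3,5-dimethoxyphenyl)-4,6-dimethoxy-2-(4-methoxyphenyl)-2,3-dihydro-1H-inden-1-yl](4-methoxyphenyl)methanone
Product: 13 [(1R,2R,3R)-3-(3,5-dihydroxyphenyl)-4,6-dihydroxy-2-(4-hydroxyphenyl)-2,3-dihydro-1H-inden-1-yl](4-hydroxyphenyl)methanone
Conditions: BBr3 (12 equiv), CH2Cl2, −78 to 0 °C; then H2O, 0 °C
Reagents that add atoms: none
Why: Lewis-acid cleavage of aryl methyl ethers with BBr3 (bromide attacks the methyl group of each boron-bound ether) should free all six phenols in one operation; the para-oxygenated aryl ketone is a poor electrophile and the cold quench limits enolisation at C1, so the three stereocentres should be carried through unchanged.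

Compound list
1 | 1,3-dimethoxybenzene | COc1cccc(OC)c1 | starting material
2 | 3,5-dimethoxybenzoyl chloride | O=C(Cl)c1cc(OC)cc(OC)c1 | starting material
3 | (2,4-dimethoxyphenyl)(3,5-dimethoxyphenyl)methanone | O=C(c1ccc(OC)cc1OC)c1cc(OC)cc(OC)c1 | intermediate
4 | 4-ethynylanisole | C#Cc1ccc(OC)cc1 | starting material
5 | 4-methoxybenzaldehyde | O=Cc1ccc(OC)cc1 | starting material
6 | lithium (4-methoxyphenyl)acetylide (not isolated) | [Li]C#Cc1ccc(OC)cc1 | intermediate
7 | lithium 1,3-bis(4-methoxyphenyl)prop-2-yn-1-olate, racemic (not isolated) | [Li]OC(C#Cc1ccc(OC)cc1)c1ccc(OC)cc1 | intermediate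
8 | 1-methoxy-4-[3-methoxy-3-(4-methoxyphenyl)prop-1-yn-1-yl]benzene, racemic | COC(C#Cc1ccc(OC)cc1)c1ccc(OC)cc1 | intermediate
9 | (1R)-1-(3,5-dimethoxyphenyl)-5,7-dimethoxy-3-[methoxy(4-methoxyphenyl)methyl]-2-(4-methoxyphenyl)-1H-inden-1-ol, both C8 epimers | COC(c1ccc(OC)cc1)C1=C(c2ccc(OC)cc2)[C@](O)(c2cc(OC)cc(OC)c2)c2c(OC)cc(OC)cc21 | intermediate
10 | [(1R)-1-(3,5-dimethoxyphenyl)-1-hydroxy-5,7-dimethoxy-2-(4-methoxyphenyl)-1H-inden-3-yl](4-methoxyphenyl)methanone | O=C(c1ccc(OC)cc1)C1=C(c2ccc(OC)cc2)[C@](O)(c2cc(OC)cc(OC)c2)c2c(OC)cc(OC)cc21 | intermediate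
11 | [(1R,2R,3S)-3-(3,5-dimethoxyphenyl)-3-hydroxy-4,6-dimethoxy-2-(4-methoxyphenyl)-2,3-dihydro-1H-inden-1-yl](4-methoxyphenyl)methanone | O=C(c1ccc(OC)cc1)[C@H]1c2cc(OC)cc(OC)c2[C@@](O)(c2cc(OC)cc(OC)c2)[C@H]1c1ccc(OC)cc1 | intermediate
12 | [(1R,2R,3R)-3-(3,5-dimethoxyphenyl)-4,6-dimethoxy-2-(4-methoxyphenyl)-2,3-dihydro-1H-inden-1-yl](4-methoxyphenyl)methanone | O=C(c1ccc(OC)cc1)[C@H]1c2cc(OC)cc(OC)c2[C@@H](c2cc(OC)cc(OC)c2)[C@H]1c1ccc(OC)cc1 | intermediate
13 | [(1R,2R,3R)-3-(3,5-dihydroxyphenyl)-4,6-dihydroxy-2-(4-hydroxyphenyl)-2,3-dihydro-1H-inden-1-yl](4-hydroxyphenyl)methanone | O=C(c1ccc(O)cc1)[C@H]1c2cc(O)cc(O)c2[C@@H](c2cc(O)cc(O)c2)[C@H]1c1ccc(O)cc1 | target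

Total step count: 7. Longest linear sequence: 6 (step 1 or step 2, then steps 3 to 7).

Steps most likely to fail

Step 3 (key step). What may go wrong: competing metalation on ring D, insertion of the alkyne in the opposite sense (then loss of methoxide to an allene), solvolysis of the allylic and benzylic C8 ether under the Lewis-acidic conditions, or poor facial discrimination in the ketone addition. The fallback uses known chemistry and places boron on C7a beforehand, so that the aryl–rhodium bond forms by transmetalation. It sets out from 2. Friedel–Crafts acylation of commercial 1-bromo-3,5-dimethoxybenzene (COc1cc(Br)cc(OC)c1) with 2 (AlCl3, CH2Cl2, 0 °C; attack ortho to bromine and para to methoxy) should give (2-bromo-4,6-dimethoxyphenyl)(3,5-dimethoxyphenyl)methanone F1. Miyaura borylation (B2pin2, Pd(dppf)Cl2, KOAc, dioxane, 90 °C) should give (3,5-dimethoxyphenyl)[2,4-dimethoxy-6-(4,4,5,5-tetramethyl-1,3,2-dioxaborolan-2-yl)phenyl]methanone F2. Asymmetric arylative annulation of F2 with alkyne 8 under a monovalent rhodium catalyst ([RhCl(C2H4)2]2, whichever enantiomer of 2,5-diphenylbicyclo[2.2.2]octa-2,5-diene leads to the (R)-carbinol, KOH, dioxane/H2O, 60 °C) proceeds by transmetalation, syn carbometalation and addition of the alkenyl–rhodium to the ketone. It comes back to the route at 9.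

Step 5. What may go wrong: the tetrasubstituted, aryl-conjugated enone may bind iridium too weakly, so that turnover stalls and the catalyst decays to hydride-bridged clusters, or hydrogen may enter from the ring D face. The fallback replaces coordination control in solution by steric control on a metal surface. It sets out from 10 and uses heterogeneous hydrogenation (Rh/Al2O3, H2 30 bar, EtOAc, rt, neutral medium to avoid hydrogenolysis of the C3–OH bond). Syn addition should occur on the face remote from ring D, which is the hydroxyl face, as in the hydrogenation of 2,3-diarylindenes to cis-indanes. It comes back to the route at 11 and makes no new compound (F0).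

Step 6. What may go wrong: proton loss from C2 of the cation and drift of the resulting alkene into conjugation with the ketone, acid-promoted epimerisation at C1, or hydride capture on the ring C face. The fallback removes the hydroxyl through a radical instead of a cation. It sets out from 11. Acylation with methyl chlorooxoacetate (COC(=O)C(=O)Cl; DMAP, Et3N, CH2Cl2, 0 °C) should give the tertiary methyl oxalate of 11, with configuration as in 11, F3. Tin hydride reduction (Bu3SnH, AIBN, toluene, 80 °C; Barton–McCombie-type deoxygenation of a tertiary oxalate) cleaves the C3–O bond homolytically, and the planar C3 radical should take hydrogen on the face anti to ring C. It comes back to the route at 12.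

Further compounds
F1 | step 3 | (2-bromo-4,6-dimethoxyphenyl)(3,5-dimethoxyphenyl)methanone | O=C(c1c(Br)cc(OC)cc1OC)c1cc(OC)cc(OC)c1
F2 | step 3 | (3,5-dimethoxyphenyl)[2,4-dimethoxy-6-(4,4,5,5-tetramethyl-1,3,2-dioxaborolan-2-yl)phenyl]methanone | O=C(c1c(B2OC(C)(C)C(C)(C)O2)cc(OC)cc1OC)c1cc(OC)cc(OC)c1
F0 | step 5 | none | none
F3 | step 6 | methyl oxalate of 11 at the C3 hydroxyl, configuration as in 11 | O=C(c1ccc(OC)cc1)[C@H]1c2cc(OC)cc(OC)c2[C@@](OC(=O)C(=O)OC)(c2cc(OC)cc(OC)c2)[C@H]1c1ccc(OC)cc1
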